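The cyclodecane ring of the target is treated as the valence isomer of a bicyclo[2.2.0]hexane (C1, C2, C3, C4, C5, C10) fused through C5–C10 to a cyclohexanone (C5–C10). Heating this strained cis-anti-cis 6-4-4 ketone breaks C1–C4 and then C5–C10, which in a single operation opens the ten-membered ring and sets the 1(10)E and 4Z double bonds beside the C6 ketone. The precursor is the head-to-head [2+2] photoadduct of an enantiopure 3-methylcyclohexenone carrying the C7 acetate and C8 silyl ether with an enantiopure 2-methylcyclobutenyl isobutyrate, so the C3 ester is already in place and no C–H oxidation follows ring opening.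

Key step: step 9

Remark on numbering: ring positions of the photoadduct and of all ten-membered compounds carry germacrane numbers (C1–C15); α/β refer to the usual germacranolide drawing with H7 α.

Assumption: the senses of induction in steps 2, 6 and 14 are taken from the standard models (Noyori–Ikariya model with the acyl-bearing arm of the dione in the place of the aryl group; Kazlauskas rule; Sharpless outcome for 2,3-disubstituted allylic alcohols); if one is opposite on these substrates, the ligand antipode (steps 2, 14) or the acylated fraction of the resolution (step 6) is used instead.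

Step 1
Reactants: 1 5-methylcyclohexane-1,3-dione; 2 methyl bromoacetate
Product: 3 methyl 2-(4-methyl-2,6-dioxocyclohexyl)acetate
Conditions: NaOMe (1.0 equiv), MeOH, 65 °C
Reagents that add atoms: none
Why: C-alkylation of the stabilised dione anion by the reactive α-bromo ester in a protic medium that disfavours O-alkylation (Stetter-type alkylation of a cyclic 1,3-dione); no stereocentre is fixed because C7 of 3 enolises freely.

Step 2
Reactants: 3 methyl 2-(4-methyl-2,6-dioxocyclohexyl)acetate
Product: 5 cis silyloxy keto ester (1R,2R), via cis-hydroxy ketone 4 (not isolated)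
Conditions: RuCl(p-cymene)[(R,R)-TsDPEN] (1 mol %), HCO2H–Et3N azeotrope, 25 °C; then tBuMe2SiOTf, 2,6-lutidine, CH2Cl2, −78 °C
Reagents that add atoms: tert-butyldimethylsilyl triflate, CC(C)(C)[Si](C)(C)OS(=O)(=O)C(F)(F)F
Why: Noyori–Ikariya asymmetric transfer hydrogenation with dynamic kinetic resolution should reduce one enantiotopic carbonyl of the rapidly enolising dione with hydride delivered anti to the C7 substituent, fixing C8 (R) and C7 (R, cis) together and stopping there because the remaining isolated ketone is a poor substrate, while immediate silylation pre-empts γ-lactone formation from the cis hydroxy ester; the methyl-bearing carbon is carried as both epimers and becomes sp2 in step 3.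

Step 3
Reactants: 5 cis silyloxy keto ester
Product: 7 enone methyl 2-[(1R,6R)-6-(tert-butyldimethylsilyloxy)-4-methyl-2-oxocyclohex-3-en-1-yl]acetate, via trimethylsilyl enol ether 6 (not isolated)
Conditions: LiN(iPr)2, Me3SiCl (in-situ quench), THF, −78 °C; then Pd(OAc)2, MeCN, 25 °C
Reagents that add atoms: none
Why: Saegusa–Ito dehydrogenation, in which kinetic deprotonation takes the unsubstituted α-CH2 (C5) in preference to the branched C7–H (as for 2,5-dialkylcyclohexanones) and β-hydride loss from the palladium enolate places the double bond at C5=C10, erasing the epimeric methyl carbon without touching C7 or C8.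

Step 4
Reactants: 8 methylenecyclobutane
Product: 9 1-methylcyclobut-1-ene
Conditions: KOtBu (cat.), DMSO, 25 °C; distillation
Reagents that add atoms: none
Why: base-mediated prototropic isomerisation to the more substituted, thermodynamically preferred endocyclic alkene, which is distilled from the equilibrium mixture.

Step 5
Reactants: 9 1-methylcyclobut-1-ene
Product: 10 rac-2-methylcyclobut-2-en-1-ol
Conditions: SeO2 (0.3 equiv), tBuOOH, CH2Cl2, 0 → 25 °C
Reagents that add atoms: tert-butyl hydroperoxide, CC(C)(C)OO
Why: Riley allylic hydroxylation, in which the ene reaction at the less substituted alkene carbon takes hydrogen from the ring CH2 attached to the methyl-bearing carbon (CH2 before CH3, as with 1-methylcyclopentene and 1-methylcyclohexene) and the [2,3]-shift restores the endocyclic double bond with oxygen on the carbon that becomes C3; the product is racemic.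

Step 6
Reactants: 10 rac-2-methylcyclobut-2-en-1-ol
Product: 11 (S)-2-methylcyclobut-2-en-1-ol
Conditions: Candida antarctica lipase B (immobilised), vinyl acetate, pentane, 25 °C, to just past half conversion
Reagents that add atoms: none
Why: lipase-catalysed kinetic resolution by transesterification, in which the (R)-alcohol should be acetylated first (Kazlauskas rule for cycloalk-2-enols) and the slower (S)-alcohol is recovered, which sets the future C3 configuration.

Step 7
Reactants: 11 (S)-2-methylcyclobut-2-en-1-ol
Product: 12 (S)-2-methylcyclobut-2-en-1-yl 2-methylpropanoate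
Conditions: iPrCOCl, pyridine, DMAP (cat.), CH2Cl2, 0 °C
Reagents that add atoms: isobutyryl chloride, CC(C)C(Cl)=O
Why: pyridine-mediated acylation of a secondary alcohol by an acid chloride, which leaves the C–O bond at the stereocentre intact, so configuration is retained.

Step 8
Reactants: 7 enone; 12 (S)-2-methylcyclobut-2-en-1-yl 2-methylpropanoate
Product: 13 cis-anti-cis 6-4-4 tricyclic ketone (head-to-head photoadduct)
Conditions: hν (350 nm, Pyrex), 12 (4 equiv), CH2Cl2, −40 °C; then neutral Al2O3 (epimerises trans-fused adducts at C5); chromatography removes head-to-tail isomers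
Reagents that add atoms: none
Why: enone–alkene [2+2] photocycloaddition through the enone triplet, in which head-to-head orientation joins the methyl-bearing C10 to the unsubstituted cyclobutene carbon C1 and C5 to C4 (the pairing found for 6-alkyl-3-methylcyclohexenones with 1-methylcyclobutene, which avoids a bond between two fully substituted carbons), the four-membered rings necessarily fuse cis, and the new centres C1, C4, C5 and C10 are all erased in step 9, so cis-fused stereoisomers of this regiochemistry converge while C3 comes from 12 and C7/C8 from 7.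

Step 9
Reactants: 13 cis-anti-cis 6-4-4 tricyclic ketone
Product: 14 (1(10)E,4Z)-cyclodecadien-6-one
Conditions: PhMe (0.005 M, degassed), silanised sealed tube, 190 °C, stopped at full conversion of 13
Reagents that add atoms: none
Why: This is the thermal bicyclo[2.2.0]hexane-to-hexa-1,5-diene isomerisation known for cyclohexenone–cyclobutene photoadducts: strain release drives homolysis of the central C1–C4 bond to a cyclohexane-1,4-diyl (tertiary at C4), which relaxes to a chair and cleaves C5–C10, the bond that lies β to both radical centres and joins a quaternary carbon to the carbon α to the ketone. The ten-membered ring is not closed by bond formation but uncovered by this two-bond fragmentation of the bonds shared by the fused rings, and both double bonds form in the same event. No stereocentre is made, and C3, C7 and C8 are spectators. The step must give 1(10)E,4Z: because the cyclohexanone is cis-fused, one of the bonds C5–C6 and C10–C9 is axial and the other equatorial on the chair diyl, so one double bond must be Z and the other E, and the arrangement with C6 axial (Z at the enone) and C9 equatorial (E at C1=C10) is expected by analogy with related 6-substituted 3-methylcyclohexenone adducts. The cis-divinylcyclohexanone is the possible drain through the reversible Cope manifold, so heating is not prolonged.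

Step 10
Reactants: 14 (1(10)E,4Z)-cyclodecadien-6-one
Product: 16 trans-fused 6α,12-lactone, via 6α-hydroxy ester 15 (not isolated)
Conditions: NaBH4, CeCl3·7H2O, MeOH, −78 °C; then PPTS (cat.), PhMe, 50 °C
Reagents that add atoms: none
Why: Luche 1,2-reduction followed by acid-catalysed lactonisation, in which hydride should add from the ring periphery to the carbonyl face that leaves H6 anti to H7 (the C7 side chain and the C8 silyl ether sitting in outward positions), giving the 6α-alcohol (6R), whose only available partner is the C7 acetate, so it closes as the trans-fused γ-lactone.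

Step 11
Reactants: 16 trans-fused 6α,12-lactone
Product: 19 α-methylene lactone, via Mannich base 17 (not isolated), via methiodide 18 (not isolated)
Conditions: LiN(iPr)2 (1.05 equiv), THF, −78 °C; Me2N=CH2 iodide (Eschenmoser's salt), −78 → 0 °C; MeI, MeOH, 25 °C; NaHCO3 (aq), CH2Cl2, 25 °C
Reagents that add atoms: N,N-dimethylmethyleneiminium iodide, C[N+](C)=C.[I-]
Why: Eschenmoser α-methylenation, in which one equivalent of amide base deprotonates the lactone α-CH2 (more acidic and far less hindered than the isobutyrate methine), the enolate undergoes a Mannich reaction with the iminium salt, and quaternisation followed by mild base-induced elimination gives the exocyclic methylene, so C11 ends sp2 and carries no stereocentre.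

Step 12
Reactants: 19 α-methylene lactone
Product: 20 8β-hydroxy α-methylene lactone
Conditions: HF·pyridine, pyridine, THF, 0 → 25 °C
Reagents that add atoms: none
Why: fluoride cleavage of the silyl ether under buffered acidic conditions, chosen because a basic fluoride source could induce translactonisation to O8 or conjugate addition to the methylene lactone.

Step 13
Reactants: 21 angelic acid
Product: 22 (Z)-2-methylbut-2-en-1-ol
Conditions: LiAlH4, Et2O, 0 °C
Reagents that add atoms: none
Why: hydride reduction of the carboxylic acid to the allylic alcohol, under which the trisubstituted Z double bond is neither reduced nor isomerised.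

Step 14
Reactants: 22 (Z)-2-methylbut-2-en-1-ol
Product: 23 [(2R,3S)-2,3-dimethyloxiran-2-yl]methanol
Conditions: Ti(OiPr)4 (cat.), D-(−)-diethyl tartrate, tBuOOH, 4 Å sieves, CH2Cl2, −20 °C
Reagents that add atoms: tert-butyl hydroperoxide, CC(C)(C)OO
Why: Sharpless asymmetric epoxidation, in which the titanium tartrate catalyst delivers oxygen to one face of the allylic alcohol (the face that gives 2R with the D-tartrate) and syn addition keeps the C3 methyl cis to CH2OH, setting both epoxide centres.

Step 15
Reactants: 23 [(2R,3S)-2,3-dimethyloxiran-2-yl]methanol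
Product: 24 (2S,3S)-2,3-dimethyloxirane-2-carboxylic acid
Conditions: RuCl3·3H2O (cat.), NaIO4, MeCN/EtOAc/H2O, 0 → 25 °C
Reagents that add atoms: water, O
Why: catalytic ruthenium tetroxide oxidation of the primary alcohol to the acid, a standard passage from 2,3-epoxy alcohols to glycidic acids that leaves both epoxide centres untouched (the C2 descriptor changes to S only through the priority change).

Step 16
Reactants: 24 (2S,3S)-2,3-dimethyloxirane-2-carboxylic acid; 20 8β-hydroxy α-methylene lactone
Product: 26 8β-epoxyangelate 3β-isobutyrate, via mixed anhydride 25 (not isolated)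
Conditions: 2,4,6-Cl3C6H2COCl, Et3N, THF, 0 °C; then 20, DMAP, PhMe, 25 °C
Reagents that add atoms: none
Why: Yamaguchi esterification, in which DMAP attacks the less hindered epoxy-acyl carbonyl of the mixed anhydride and the acylpyridinium acylates the hindered 8β-hydroxyl; the acid has no enolisable position (C2 is quaternary), so no stereocentre changes.

Step 17
Reactants: 26 8β-epoxyangelate 3β-isobutyrate
Product: 27 CNP0117882.1
Conditions: mCPBA, NaHCO3, CH2Cl2, 0 °C
Reagents that add atoms: 3-chloroperoxybenzoic acid, OOC(=O)c1cccc(Cl)c1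
Why: Prilezhaev epoxidation, in which the peracid selects the isolated, electron-rich trisubstituted C1=C10 bond over C4=C5 (flanked by two allylic C–O groups) and the conjugated methylene and attacks its exposed outer face in the heliangolide conformation, so the E alkene should give the trans 1β,10α-epoxide (1R,10R).

Compound list

1 | 5-methylcyclohexane-1,3-dione | CC1CC(=O)CC(=O)C1 | starting material
2 | methyl bromoacetate | COC(=O)CBr | starting material
3 | methyl 2-(4-methyl-2,6-dioxocyclohexyl)acetate (largely enolic) | COC(=O)CC1C(=O)CC(C)CC1=O | intermediate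
4 | methyl 2-[(1R,2R)-2-hydroxy-4-methyl-6-oxocyclohexyl]acetate (cis; both C4 epimers; not isolated) | O=C1CC(C)C[C@@H](O)[C@H]1CC(=O)OC | intermediate
5 | methyl 2-[(1R,2R)-2-(tert-butyldimethylsilyloxy)-4-methyl-6-oxocyclohexyl]acetate (both C4 epimers) | O=C1CC(C)C[C@@H](O[Si](C)(C)C(C)(C)C)[C@H]1CC(=O)OC | intermediate
6 | methyl 2-[(1R,6R)-6-(tert-butyldimethylsilyloxy)-4-methyl-2-(trimethylsilyloxy)cyclohex-2-en-1-yl]acetate (not isolated) | C[Si](C)(C)OC1=CC(C)C[C@@H](O[Si](C)(C)C(C)(C)C)[C@H]1CC(=O)OC | intermediate
7 | methyl 2-[(1R,6R)-6-(tert-butyldimethylsilyloxy)-4-methyl-2-oxocyclohex-3-en-1-yl]acetate | O=C1C=C(C)C[C@@H](O[Si](C)(C)C(C)(C)C)[C@H]1CC(=O)OC | intermediate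
8 | methylenecyclobutane | C=C1CCC1 | starting material
9 | 1-methylcyclobut-1-ene | CC1=CCC1 | intermediate
10 | rac-2-methylcyclobut-2-en-1-ol | CC1=CCC1O | intermediate
11 | (S)-2-methylcyclobut-2-en-1-ol | O[C@H]1CC=C1C | intermediate
12 | (S)-2-methylcyclobut-2-en-1-yl 2-methylpropanoate | CC(C)C(=O)O[C@H]1CC=C1C | intermediate
13 | cis-anti-cis tricyclo[4.4.0.0(2,5)]decanone photoadduct: C6 ketone, methyls on C4 and C10, H5 cis to 10-CH3, 4-CH3 cis to H1, cyclobutanes on the α face (away from 8β-OSiMe2tBu and 7β-CH2CO2Me), 3-isobutyryloxy endo (3S,7R,8R) | O=C1[C@@H]2[C@@]3(C)[C@@H](OC(=O)C(C)C)C[C@H]3[C@]2(C)C[C@@H](O[Si](C)(C)C(C)(C)C)[C@H]1CC(=O)OC | intermediate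
14 | methyl 2-[(1R,3Z,5S,7E,10R)-10-(tert-butyldimethylsilyloxy)-4,8-dimethyl-5-(2-methylpropanoyloxy)-2-oxocyclodeca-3,7-dien-1-yl]acetate (germacrane: 1(10)E,4Z, 6-oxo, 3β-isobutyrate, 8β-silyl ether, 7αH) | O=C1/C=C(/C)[C@@H](OC(=O)C(C)C)C/C=C(\C)C[C@@H](O[Si](C)(C)C(C)(C)C)[C@H]1CC(=O)OC | intermediate
15 | 6α-hydroxy ester (6R): methyl ester of the 1(10)E,4Z-dien-6α-ol with 3β-isobutyrate and 8β-silyl ether (not isolated) | O[C@@H]1/C=C(/C)[C@@H](OC(=O)C(C)C)C/C=C(\C)C[C@@H](O[Si](C)(C)C(C)(C)C)[C@H]1CC(=O)OC | intermediate
16 | (1(10)E,4Z)-8β-(tert-butyldimethylsilyloxy)-3β-isobutyryloxy-13-norgermacra-1(10),4-dien-12,6α-olide (trans-fused lactone, 7αH) | C1C(=O)O[C@@H]2/C=C(/C)[C@@H](OC(=O)C(C)C)C/C=C(\C)C[C@@H](O[Si](C)(C)C(C)(C)C)[C@@H]12 | intermediate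
17 | 11-(dimethylaminomethyl) derivative of 16 (Mannich base, C11 epimers; not isolated) | CN(C)CC1C(=O)O[C@@H]2/C=C(/C)[C@@H](OC(=O)C(C)C)C/C=C(\C)C[C@@H](O[Si](C)(C)C(C)(C)C)[C@@H]12 | intermediate
18 | trimethylammonium iodide of 17 (not isolated) | C[N+](C)(C)CC1C(=O)O[C@@H]2/C=C(/C)[C@@H](OC(=O)C(C)C)C/C=C(\C)C[C@@H](O[Si](C)(C)C(C)(C)C)[C@@H]12.[I-] | intermediate
19 | (1(10)E,4Z)-8β-(tert-butyldimethylsilyloxy)-3β-isobutyryloxygermacra-1(10),4,11(13)-trien-12,6α-olide | C=C1C(=O)O[C@@H]2/C=C(/C)[C@@H](OC(=O)C(C)C)C/C=C(\C)C[C@@H](O[Si](C)(C)C(C)(C)C)[C@@H]12 | intermediate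
20 | (1(10)E,4Z)-8β-hydroxy-3β-isobutyryloxygermacra-1(10),4,11(13)-trien-12,6α-olide (3S,6R,7R,8R) | C=C1C(=O)O[C@@H]2/C=C(/C)[C@@H](OC(=O)C(C)C)C/C=C(\C)C[C@@H](O)[C@@H]12 | intermediate
21 | angelic acid, (Z)-2-methylbut-2-enoic acid | C/C=C(/C)C(=O)O | starting material
22 | (Z)-2-methylbut-2-en-1-ol | C/C=C(/C)CO | intermediate
23 | [(2R,3S)-2,3-dimethyloxiran-2-yl]methanol | OC[C@@]1(C)O[C@H]1C | intermediate
24 | (2S,3S)-2,3-dimethyloxirane-2-carboxylic acid (epoxyangelic acid) | OC(=O)[C@@]1(C)O[C@H]1C | intermediate
25 | (2S,3S)-2,3-dimethyloxirane-2-carboxylic 2,4,6-trichlorobenzoic anhydride (not isolated) | O=C(OC(=O)c1c(Cl)cc(Cl)cc1Cl)[C@@]1(C)O[C@H]1C | intermediate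
26 | (1(10)E,4Z)-8β-[(2S,3S)-2,3-epoxy-2-methylbutanoyloxy]-3β-isobutyryloxygermacra-1(10),4,11(13)-trien-12,6α-olide | C=C1C(=O)O[C@@H]2/C=C(/C)[C@@H](OC(=O)C(C)C)C/C=C(\C)C[C@@H](OC(=O)[C@@]3(C)O[C@H]3C)[C@@H]12 | intermediate
27 | CNP0117882.1: (1R,3S,6R,7R,8R,10R)-1β,10α-epoxy-8β-[(2S,3S)-2,3-epoxy-2-methylbutanoyloxy]-3β-isobutyryloxygermacra-4Z,11(13)-dien-12,6α-olide | C=C1C(=O)O[C@@H]2/C=C(/C)[C@@H](OC(=O)C(C)C)C[C@H]3O[C@]3(C)C[C@@H](OC(=O)[C@@]3(C)O[C@H]3C)[C@@H]12 | target

Total step count: 17.
Longest linear sequence: 11 steps (steps 4, 5, 6, 7, 8, 9, 10, 11, 12, 16, 17, from methylenecyclobutane).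

Steps most likely to fail

Step 9. The E,Z-dienone may drain into the cis-divinylcyclohexanone by Cope rearrangement at the temperature needed for ring opening, or the diyl may partition towards the other E,Z isomer. The fallback sets out from 13 and removes the carbonyl during the thermolysis, a tactic known for carbinols of such photoadducts. The ketone is reduced (NaBH4, CeCl3·7H2O, MeOH, −78 °C) and the crude carbinol is capped at once (Et3SiOTf, 2,6-lutidine) as tricyclic triethylsilyl ether F1 (either C6 epimer serves). Heating as in step 9 should open it to cyclodecadienyl triethylsilyl ether F2. Selective loss of the triethylsilyl group (PPTS, MeOH, 0 °C) gives cyclodecadien-6-ol F3, and Dess–Martin oxidation comes back to the route at 14.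

Step 8. The hindered, chiral cyclobutene may add slowly or with head-to-tail orientation, and the face preferences of the two chiral partners are not matched for the anti-fused adduct. The fallback sets out from 7 and 9 and also by-passes steps 5 to 7. Irradiation of 7 with an excess of the unsubstituted alkene 9 gives parent photoadduct F4, and thermolysis as in step 9 gives parent dienone F5. O3 is then brought in through the extended silyl dienol ether F6 (tBuMe2SiOTf, Et3N) and its oxidation with dimethyldioxirane (vinylogous Rubottom oxidation) to 3β-hydroxy dienone F7, which is separated from its C3 epimer. Isobutyric anhydride with DMAP then comes back to the route at 14.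

Step 10. Facial selectivity of hydride delivery to the C6 carbonyl may be poor or reversed, giving the 6β-alcohol, which closes onto the ester as the cis lactone. The fallback sets out from 14 and corrects C6 by inversion. The reduction product is collected as cis-fused lactone F8, which is opened with LiOH (1.1 equiv, THF/H2O, 0 °C; the γ-lactone opens far faster than the hindered isobutyrate) to 6β-hydroxy acid F9. Mitsunobu lactonisation (PPh3, diisopropyl azodicarboxylate, PhMe, 0 °C) then closes the ring with inversion at C6 and comes back to the route at 16.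

Further compounds

F1 | step 9 | tricyclic C6 carbinol triethylsilyl ether of 13 (C6 epimers) | CC[Si](CC)(CC)OC1[C@@H]2[C@@]3(C)[C@@H](OC(=O)C(C)C)C[C@H]3[C@]2(C)C[C@@H](O[Si](C)(C)C(C)(C)C)[C@H]1CC(=O)OC
F2 | step 9 | (1(10)E,4Z)-cyclodecadienyl triethylsilyl ether (C6 epimers) | CC[Si](CC)(CC)OC1/C=C(/C)[C@@H](OC(=O)C(C)C)C/C=C(\C)C[C@@H](O[Si](C)(C)C(C)(C)C)[C@H]1CC(=O)OC
F3 | step 9 | (1(10)E,4Z)-cyclodecadien-6-ol (C6 epimers) | OC1/C=C(/C)[C@@H](OC(=O)C(C)C)C/C=C(\C)C[C@@H](O[Si](C)(C)C(C)(C)C)[C@H]1CC(=O)OC
F4 | step 8 | parent cis-anti-cis photoadduct without the C3 ester | O=C1[C@@H]2[C@@]3(C)CC[C@H]3[C@]2(C)C[C@@H](O[Si](C)(C)C(C)(C)C)[C@H]1CC(=O)OC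
F5 | step 8 | parent (1(10)E,4Z)-cyclodecadien-6-one without the C3 ester | O=C1/C=C(/C)CC/C=C(\C)C[C@@H](O[Si](C)(C)C(C)(C)C)[C@H]1CC(=O)OC
F6 | step 8 | extended tert-butyldimethylsilyl dienol ether of F5 (C3=C4, C5=C6) | CC(C)(C)[Si](C)(C)OC1=CC(C)=CC/C=C(\C)C[C@@H](O[Si](C)(C)C(C)(C)C)[C@H]1CC(=O)OC
F7 | step 8 | 3β-hydroxy (3S) derivative of F5 | O=C1/C=C(/C)[C@@H](O)C/C=C(\C)C[C@@H](O[Si](C)(C)C(C)(C)C)[C@H]1CC(=O)OC
F8 | step 10 | cis-fused 6β,12-lactone (C6 epimer of 16) | C1C(=O)O[C@H]2/C=C(/C)[C@@H](OC(=O)C(C)C)C/C=C(\C)C[C@@H](O[Si](C)(C)C(C)(C)C)[C@@H]12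
F9 | step 10 | 6β-hydroxy acid from F8 | O[C@H]1/C=C(/C)[C@@H](OC(=O)C(C)C)C/C=C(\C)C[C@@H](O[Si](C)(C)C(C)(C)C)[C@H]1CC(=O)O
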